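Ring A of the target (C1–C5, C10, with the C4 methyl/carboxyl pair, 5α-H and the C10 methyl) is taken intact from (+)-dehydroabietic acid. Its arene is cut away to a B-nor ketone whose five-membered ring holds C5, C6, C7, C10 and the future C8 as a carbonyl. Everything rests on the C9–C10 disconnection: in a 1-(1-bromoalkyl)cyclopentanol, silver-induced semipinacol shift of C10 from C8 to the exocyclic C9 expands this ring to six-membered ring B (C5–C10) and, in the same operation, sets C9 with its propanoate chain next to a C8 ketone, which is then methylenated and hydrated from the α-face.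

Key step: step 6

Remark: labdane numbering of the target is used throughout (C4 bears CH3/CO2H, C8 the acetoxy group, C9 the propanoic chain, C10 the angular methyl; α is the face opposite the C10 methyl). The ring carbonyl carbon of 6 is the old abietane C9 and becomes C8 of the target.

Step 1
Reactants: 1 (+)-dehydroabietic acid
Product: 2 4-(trifluoromethyl)benzyl dehydroabietate
Conditions: 4-CF3C6H4CH2Br, K2CO3, DMF, rt
Reagents that add atoms: 4-(trifluoromethyl)benzyl bromide, FC(F)(F)c1ccc(CBr)cc1
Why: SN2 O-alkylation of the carboxylate is insensitive to the crowding at C4 and installs an ester whose CF3-deactivated ring should survive ozone yet be hydrogenolysed in step 10.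

Step 2
Reactants: 2 4-(trifluoromethyl)benzyl dehydroabietate
Product: 4 seco-diacid monoester, via bis(2-oxoaldehyde) 3 (not isolated)
Conditions: O3 (excess), AcOH/EtOAc, 0 °C; then 30% H2O2, HCO2H, 50 °C
Reagents that add atoms: ozone, [O-][O+]=O; hydrogen peroxide, OO
Why: Arene ozonolysis with oxidative work-up cleaves the electron-rich trialkylbenzene ring (either Kekulé mode) to α-dicarbonyl units at the two ring-fusion carbons, which H2O2 cuts to the two carboxylic acids, while C4, C5 and C10 carry no acidic hydrogen and are untouched.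

Step 3
Reactants: 4 seco-diacid monoester
Product: 6 B-nor ketone, via cyclic anhydride 5 (not isolated)
Conditions: Ac2O, NaOAc, 140 °C; then 250 °C, N2
Reagents that add atoms: none
Why: Blanc cyclisation (ketonic decarboxylation of an adipic-type 1,6-diacid through its anhydride): only C7 has α-hydrogens, so it acylates the carboxyl on C10 and CO2 is lost to give the trans-fused cyclopentanone, as in homocamphoric acid to camphor; the C18 ester is no anhydride partner and stays out.

Step 4
Reactants: 6 B-nor ketone; 7 vinylmagnesium bromide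
Product: 8 vinyl carbinol
Conditions: CeCl3, THF, −78 → 0 °C; aq NH4Cl
Reagents that add atoms: none
Why: Grignard 1,2-addition (CeCl3 suppresses enolisation) to the neopentyl cyclopentanone from the α-face anti to the angular methyl, as with 17-oxo steroids, should give the 8β-ol, a stereocentre that is erased in step 6; the hindered C18 ester does not react.

Step 5
Reactants: 8 vinyl carbinol; 9 benzyl bromoacetate
Product: 10 bromohydrin ester
Conditions: fac-Ir(ppy)3 (1 mol %), MeCN, blue LEDs, rt
Reagents that add atoms: none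
Why: Kharasch atom-transfer radical addition: the electrophilic benzyloxycarbonylmethyl radical adds to the terminal vinyl carbon (C11) and the C9 radical takes bromine from 9, forming C11–C12 and C9–Br; both C9 epimers form, which is harmless because C9 is equilibrated in step 6.

Step 6
Reactants: 10 bromohydrin ester
Product: 12 8-oxo diester, via C9-epimeric ketone 11 (not isolated)
Conditions: AgBF4, 2,6-di-tert-butyl-4-methylpyridine, CH2Cl2, −20 °C → rt; filter; DBU (0.3 equiv), rt
Reagents that add atoms: none
Why: Ag(I) pulls bromide from C9 while the C8–C10 σ-bond, antiperiplanar to C–Br, shifts to C9 and the carbinol oxygen collapses to the C8 ketone (semipinacol rearrangement, the reaction type of the D-homoannulation of 17-hydroxy-20-sulfonyloxy or 20-amino pregnanes). The five-membered ring (C5, C6, C7, C8, C10) thereby becomes six-membered ring B by a 1,2-alkyl shift; no ring is closed by cyclisation. The selectivity needed is migration of C10 over C7: the quaternary C10 is the better cation-stabilising migrating group and the substituted C9 favours the rotamer with C–Br anti to C8–C10, as C13 migrates in the steroid precedent. C9 is formed with inversion from a C9-epimeric bromide, so both epimers arise; being α to the new ketone it is equilibrated by DBU to the equatorial 9β-chain (9α-H) isomer, controlled by the trans-decalin and the axial C10 methyl. The pyridine base binds HBF4 so that the benzylic esters stay intact.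

Step 7
Reactants: 12 8-oxo diester
Product: 13 8(17)-methylene diester
Conditions: Ph3PCH3Br, KHMDS, THF, 0 °C → rt
Reagents that add atoms: methyltriphenylphosphonium bromide, C[P+](c1ccccc1)(c1ccccc1)c1ccccc1.[Br-]
Why: Wittig methylenation of the C8 ketone; the esters should tolerate the non-stabilised ylide at this temperature and any enolisation only returns the thermodynamic 9α-H epimer.

Step 8
Reactants: 13 8(17)-methylene diester
Product: 15 8α-hydroxy diester, via tertiary hydroperoxide 14 (not isolated)
Conditions: Mn(dpm)3 (10 mol %), PhSiH3, O2 (1 atm), i-PrOH/CH2Cl2, 0 °C → rt; then PPh3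
Reagents that add atoms: dioxygen, O=O
Why: Mukaiyama hydration (hydrogen-atom transfer to the 1,1-disubstituted alkene, O2 capture, hydroperoxide reduction) gives the Markovnikov tertiary alcohol; O2 should approach the planar C8 radical from the equatorial α-face because the β-axial path is blocked by the syn-axial C10 methyl, setting 8α-OH/8β-CH3.

Step 9
Reactants: 15 8α-hydroxy diester
Product: 16 8α-acetoxy diester
Conditions: AcCl, PhNMe2, CH2Cl2, 0 °C → rt
Reagents that add atoms: acetyl chloride, CC(=O)Cl
Why: Acylation of the hindered tertiary alcohol under the conditions used for sclareol-type 8-ols, with retention at C8; C13 is still an ester, so no mixed anhydride can lactonise onto O8.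

Step 10
Reactants: 16 8α-acetoxy diester
Product: 17 target diacid CNP0196050.1
Conditions: H2 (1 atm), 10% Pd/C, EtOAc, rt
Reagents that add atoms: none
Why: Catalytic hydrogenolysis cleaves both benzylic esters under neutral conditions that leave the tertiary acetate and all stereocentres untouched.

Compound list

1 | (+)-dehydroabietic acid, abieta-8,11,13-trien-18-oic acid, (1R,4aS,10aR); 4β-CH3, 4α-CO2H, 5α-H, 10β-CH3 | CC(C)c1cc2c(cc1)[C@]3(CCC[C@@]([C@@H]3CC2)(C)C(=O)O)C | starting material
2 | 4-(trifluoromethyl)benzyl dehydroabietate, configuration of 1 | CC(C)c1cc2c(cc1)[C@]3(CCC[C@@]([C@@H]3CC2)(C)C(=O)OCc4ccc(cc4)C(F)(F)F)C | intermediate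
3 | bis(2-oxoaldehyde): ring A of 2 in which C10 carries CH3 and C(=O)CHO and C5 carries H and CH2CH2C(=O)CHO (carbonyl form of the ozonolysis stage) | O=CC(=O)[C@]1(CCC[C@@]([C@@H]1CCC(=O)C=O)(C)C(=O)OCc2ccc(cc2)C(F)(F)F)C | intermediate (not isolated)
4 | seco-diacid monoester: cyclohexane ring A in which C10 carries CH3 and CO2H, C5 carries H and CH2CH2CO2H, C4 carries CH3 and the 4-(trifluoromethyl)benzyl ester; configuration of 1 | OC(=O)[C@]1(CCC[C@@]([C@@H]1CCC(=O)O)(C)C(=O)OCc2ccc(cc2)C(F)(F)F)C | intermediate
5 | seven-membered cyclic anhydride (oxepane-2,7-dione) of 4 | O=C1OC(=O)CC[C@@H]2[C@]1(C)CCC[C@@]2(C)C(=O)OCc3ccc(cc3)C(F)(F)F | intermediate (not isolated)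
6 | B-nor ketone: 4-(trifluoromethyl)benzyl trans-4,7a-dimethyl-1-oxo-octahydroindene-4-carboxylate; five-membered ring = C5, C6, C7, C8(=O), C10; 5α-H, 10β-CH3, 4β-CH3, 4α-ester | O=C1CC[C@@H]2[C@]1(C)CCC[C@@]2(C)C(=O)OCc3ccc(cc3)C(F)(F)F | intermediate
7 | vinylmagnesium bromide | C=C[Mg]Br | starting material
8 | vinyl carbinol: 6 with C8 carrying β-OH and α-vinyl (C9=C11) | C=C[C@]1(O)CC[C@@H]2[C@]1(C)CCC[C@@]2(C)C(=O)OCc3ccc(cc3)C(F)(F)F | intermediate
9 | benzyl bromoacetate | BrCC(=O)OCc1ccccc1 | starting material
10 | bromohydrin ester: benzyl 4-bromo-4-(8β-hydroxy B-nor bicycle-8-yl)butanoate, both C9 epimers | O=C(OCc3ccccc3)CCC(Br)[C@]1(O)CC[C@@H]2[C@]1(C)CCC[C@@]2(C)C(=O)OCc4ccc(cc4)C(F)(F)F | intermediate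
11 | ring-expanded 8-oxo diester as a mixture of C9 epimers | O=C1CC[C@@H]2[C@](C)(CCC[C@@]2(C)C(=O)OCc3ccc(cc3)C(F)(F)F)C1CCC(=O)OCc4ccccc4 | intermediate (not isolated)
12 | 13-benzyl 18-[4-(trifluoromethyl)benzyl] 8-oxo-14,15,16,17-tetranorlabdane-13,18-dioate; trans-decalin, 5α-H, 9α-H, 10β-CH3 | O=C1CC[C@@H]2[C@](C)(CCC[C@@]2(C)C(=O)OCc3ccc(cc3)C(F)(F)F)[C@H]1CCC(=O)OCc4ccccc4 | intermediate
13 | 13-benzyl 18-[4-(trifluoromethyl)benzyl] 14,15,16-trinorlabd-8(17)-ene-13,18-dioate | C=C1CC[C@@H]2[C@](C)(CCC[C@@]2(C)C(=O)OCc3ccc(cc3)C(F)(F)F)[C@H]1CCC(=O)OCc4ccccc4 | intermediate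
14 | 8α-hydroperoxy-8β-methyl diester | OO[C@]1(C)CC[C@@H]2[C@](C)(CCC[C@@]2(C)C(=O)OCc3ccc(cc3)C(F)(F)F)[C@H]1CCC(=O)OCc4ccccc4 | intermediate (not isolated)
15 | 13-benzyl 18-[4-(trifluoromethyl)benzyl] 8α-hydroxy-14,15,16-trinorlabdane-13,18-dioate | O[C@]1(C)CC[C@@H]2[C@](C)(CCC[C@@]2(C)C(=O)OCc3ccc(cc3)C(F)(F)F)[C@H]1CCC(=O)OCc4ccccc4 | intermediate
16 | 13-benzyl 18-[4-(trifluoromethyl)benzyl] 8α-acetoxy-14,15,16-trinorlabdane-13,18-dioate | CC(=O)O[C@]1(C)CC[C@@H]2[C@](C)(CCC[C@@]2(C)C(=O)OCc3ccc(cc3)C(F)(F)F)[C@H]1CCC(=O)OCc4ccccc4 | intermediate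
17 | 8α-acetoxy-14,15,16-trinorlabdane-13,18-dioic acid (CNP0196050.1) | CC(=O)O[C@]1(C)CC[C@@H]2[C@](C)(CCC[C@@]2(C)C(=O)O)[C@H]1CCC(=O)O | target

Total step count: 10. Longest linear sequence: 10 steps (1 → 17).

Steps most likely to fail

Step 6. The C7 methylene may migrate instead of C10, or the ester carbonyl may capture the developing C9 cation (lactone formation) before the 1,2-shift. The fallback sets out from 6 and comes back at 12. Wittig olefination of 6 with the ylide of (3-carboxypropyl)triphenylphosphonium bromide (NaHMDS, THF) would give the alkylidene acid F1, and BnBr/K2CO3 in DMF the benzyl ester F2. [Hydroxy(tosyloxy)iodo]benzene in 95% MeOH then rearranges the exocyclic alkene oxidatively (Wittig–ring-expansion sequence): the iodane on C9 leaves as C10 shifts to C9. DBU equilibration of C9 returns 12.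

Step 3. Thermal ketonisation may lose out to polymeric anhydride formation and decomposition at 250 °C. The fallback sets out from 4 and comes back at 6. MeOH with catalytic H2SO4 at rt should esterify only the unhindered chain acid, giving the mono methyl ester F3. Oxalyl chloride converts the neopentyl acid into the acid chloride F4. LiHMDS (2.2 equiv, THF, −78 °C) closes the ring by intramolecular C-acylation of the ester enolate, giving the β-keto ester F5; the acid chloride outcompetes the C18 ester as electrophile. Krapcho demethoxycarbonylation (LiCl, wet DMSO, 140 °C) returns 6.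

Step 8. Facial selectivity in the O2 capture of the C8 radical may be poor (8-epi alcohol), or the radical may be reduced to the 8-H alkane. The fallback sets out from 13 and comes back at 15. mCPBA (CH2Cl2, NaHCO3) should epoxidise from the less hindered α-face to the 8α,17-epoxide F6. Sodium phenylselenide (PhSeSePh, NaBH4, EtOH) opens it at the primary C17 to the hydroxy selenide F7. Bu3SnH/AIBN (toluene, 80 °C) removes selenium and returns 15.

Further compounds

F1 | step 6 | alkylidene acid: 4-[B-nor bicycle-8-ylidene]butanoic acid, C8=C9 isomer mixture, C18 4-(trifluoromethyl)benzyl ester | OC(=O)CCC=C1CC[C@@H]2[C@]1(C)CCC[C@@]2(C)C(=O)OCc3ccc(cc3)C(F)(F)F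
F2 | step 6 | benzyl ester of F1 | O=C(OCc4ccccc4)CCC=C1CC[C@@H]2[C@]1(C)CCC[C@@]2(C)C(=O)OCc3ccc(cc3)C(F)(F)F
F3 | step 3 | mono methyl ester of 4 (chain CO2CH3, free acid on C10) | OC(=O)[C@]1(CCC[C@@]([C@@H]1CCC(=O)OC)(C)C(=O)OCc2ccc(cc2)C(F)(F)F)C
F4 | step 3 | acid chloride of F3 | ClC(=O)[C@]1(CCC[C@@]([C@@H]1CCC(=O)OC)(C)C(=O)OCc2ccc(cc2)C(F)(F)F)C
F5 | step 3 | β-keto ester: 6 carrying CO2CH3 on C7 (C7 epimers/enol) | O=C1C(C(=O)OC)C[C@@H]2[C@]1(C)CCC[C@@]2(C)C(=O)OCc3ccc(cc3)C(F)(F)F
F6 | step 8 | 8α,17-epoxide of 13 | O1C[C@]12CC[C@@H]3[C@](C)(CCC[C@@]3(C)C(=O)OCc4ccc(cc4)C(F)(F)F)[C@H]2CCC(=O)OCc5ccccc5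
F7 | step 8 | 8α-hydroxy-17-(phenylselanyl) diester | O[C@]1(C[Se]c5ccccc5)CC[C@@H]2[C@](C)(CCC[C@@]2(C)C(=O)OCc3ccc(cc3)C(F)(F)F)[C@H]1CCC(=O)OCc4ccccc4
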